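**Plan**
1. Retrosynthesis: the two acetates come from the 7,15-diol, the C7 carbinol from the 8-en-7-one, and this enone from its tautomer with an exocyclic C9=C11 alkene and a C6=C7 silyl enol ether.
2. In that tautomer ring B is a [4+2] adduct: C5–C6–C7(O)–C8 is a 2-silyloxy diene, C9–C10 (C9 carrying exocyclic C11) is one π bond of an allene C10=C9=C11, and C1–C4 of ring A is the tether, so C5–C10 and C8–C9 are cut together.
3. The acyclic chain is cut at C5=C6 (Horner–Wadsworth–Emmons), at C1–C10 (copper-catalysed anti-SN2′ coupling of an alkylborane with a propargylic phosphate, which also makes the allene) and at C11–C12 (vinylogous Mukaiyama aldol).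
4. Forward: the C9–C15 fragment and the C1–C5 fragment are joined, the C6–C8 ketone unit is added, rings A and B then close in one thermal cycloaddition, and the exocyclic alkene is moved into ring B.
5. Stereochemistry: catalytic aldol sets the C11 carbinol, anti-SN2′ turns it into the allene axis, the axis sets C10, the transition-state geometry sets C5 (trans fusion), CBS reduction sets C7, and the aldol gives 13E.

Key step: step 12

Remark: locants C1–C20 follow labdane numbering (ring A C1–C5 and C10, ring B C5–C10, chain C11–C15, methyls C16–C20).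
Remark: in step 3 the (S,S)-catalyst is taken to open the Si face of the ynal, as its usual model predicts; should the sense prove opposite, the antipode is used and nothing else changes.

**Step 1**
Reactants: 1 but-2-yn-1-ol
Product: 2 but-2-ynal
Conditions: activated MnO2 (10 equiv), CH2Cl2, 25 °C; filtered, dried, used as solution
Reagents that add atoms: none
Why: Activated MnO2 oxidises propargylic alcohols selectively to ynals without over-oxidation, and the volatile aldehyde is carried on as a dried solution.

**Step 2**
Reactants: 3 methyl 3-methylbut-2-enoate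
Product: 4 tert-butyl[(1-methoxy-3-methylbuta-1,3-dien-1-yl)oxy]dimethylsilane
Conditions: LDA (commercial solution), THF, −78 °C; then TBSCl, DMPU, −78 to 25 °C
Reagents that add atoms: tert-butyldimethylsilyl chloride, CC(C)(C)[Si](C)(C)Cl
Why: Kinetic γ-deprotonation of the senecioate gives the extended lithium dienolate, which is O-silylated to the vinylketene silyl acetal needed for the vinylogous Mukaiyama aldol reaction.

**Step 3**
Reactants: 2 but-2-ynal; 4 silyl dienolate
Product: 5 methyl (2E,5S)-5-hydroxy-3-methyloct-2-en-6-ynoate
Conditions: SiCl4 (1.1 equiv), (S,S)-bisphosphoramide [two (S)-N,N′-dimethyl-1,1′-binaphthyl-2,2′-diamine P(=O) units joined through N,N′-dimethylpentane-1,5-diamine] (2 mol %), i-Pr2NEt (10 mol %), CH2Cl2, −78 °C; aqueous NaHCO3/KF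
Reagents that add atoms: none
Why: Catalytic enantioselective vinylogous Mukaiyama aldol reaction in which the chiral Lewis-base-bound trichlorosilyl cation activates the ynal and the dienolate attacks through its γ-carbon on the Si face, which sets the (5S) carbinol centre and delivers the (2E) trisubstituted enoate.

**Step 4**
Reactants: 5 hydroxy enoate
Product: 6 (2E,5S)-3-methyloct-2-en-6-yne-1,5-diol
Conditions: i-Bu2AlH (DIBAL-H, 3.5 equiv), CH2Cl2, −78 to −20 °C; Rochelle salt
Reagents that add atoms: none
Why: DIBAL-H reduces the conjugated ester to the primary allylic alcohol by 1,2-hydride delivery at low temperature without touching the alkyne, the trisubstituted alkene or the carbinol centre.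

**Step 5**
Reactants: 6 diol
Product: 7 (4S,6E)-8-[(tert-butyldiphenylsilyl)oxy]-6-methyloct-6-en-2-yn-4-ol
Conditions: TBDPSCl (1.05 equiv), imidazole, CH2Cl2, −20 to 0 °C
Reagents that add atoms: tert-butyldiphenylsilyl chloride, CC(C)(C)[Si](Cl)(c1ccccc1)c1ccccc1
Why: The bulky silyl chloride discriminates the primary allylic hydroxyl from the secondary propargylic one (selective silylation).

**Step 6**
Reactants: 7 propargylic alcohol
Product: 8 (4S,6E)-8-[(tert-butyldiphenylsilyl)oxy]-6-methyloct-6-en-2-yn-4-yl diethyl phosphate
Conditions: ClP(O)(OEt)2, pyridine, 4-(dimethylamino)pyridine (5 mol %), CH2Cl2, 0 °C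
Reagents that add atoms: diethyl chlorophosphate, CCOP(=O)(Cl)OCC
Why: Phosphorylation of the secondary propargylic alcohol with retention turns it into the leaving group for the copper-catalysed γ-substitution.

**Step 7**
Reactants: 9 2,2-dimethylpent-4-enal
Product: 10 5,5-dimethoxy-4,4-dimethylpent-1-ene
Conditions: HC(OMe)3 (5 equiv, neat), p-TsOH·H2O (1 mol %), 25 °C; Et3N quench
Reagents that add atoms: trimethyl orthoformate, COC(OC)OC
Why: Acid-catalysed acetalisation with the orthoformate masks the non-enolisable neopentyl aldehyde against the borane and the organocopper species of the next step.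

**Step 8**
Reactants: 10 alkenyl acetal; 8 propargylic phosphate
Product: 12 tert-butyl{[(2E)-12,12-dimethoxy-3,7,11,11-tetramethyldodeca-2,5,6-trien-1-yl]oxy}diphenylsilane with (aR) allene axis, via alkylborane 11 (not isolated)
Conditions: 9-BBN dimer, THF, 60 °C; KOtBu (1 equiv, borate formation), then CuOAc (10 mol %) and 8, THF, 25 °C
Reagents that add atoms: none
Why: Anti-Markovnikov hydroboration of the terminal alkene followed by copper-catalysed γ-selective, 1,3-anti stereospecific (SN2′) coupling of the alkylborate with the propargylic phosphate forms the C1–C10 bond and converts the (S) carbinol centre into the (aR) allene axis.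

**Step 9**
Reactants: 12 allene acetal
Product: 13 (10E)-12-[(tert-butyldiphenylsilyl)oxy]-2,2,6,10-tetramethyldodeca-6,7,10-trienal with (aR) allene axis
Conditions: pyridinium p-toluenesulfonate (0.2 equiv), acetone/H2O 10:1, 55 °C
Reagents that add atoms: water, O
Why: Mild acid hydrolysis of the dimethyl acetal frees the aldehyde while the allene and the silyl ether are left intact.

**Step 10**
Reactants: 13 allene aldehyde; 14 diethyl (2-oxobutyl)phosphonate
Product: 15 (4E,14E)-16-[(tert-butyldiphenylsilyl)oxy]-6,6,10,14-tetramethylhexadeca-4,10,11,14-tetraen-3-one with (aR) allene axis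
Conditions: activated Ba(OH)2 (0.8 equiv), THF/H2O 40:1, 25 °C
Reagents that add atoms: none
Why: Horner–Wadsworth–Emmons olefination of the hindered, non-enolisable aldehyde with the β-ketophosphonate gives the (E)-enone.

**Step 11**
Reactants: 15 allene enone
Product: 16 (2Z,4E,14E)-3-[(tert-butyldimethylsilyl)oxy]-16-[(tert-butyldiphenylsilyl)oxy]-6,6,10,14-tetramethylhexadeca-2,4,10,11,14-pentaene with (aR) allene axis
Conditions: TBSOTf (1.3 equiv), Et3N (2 equiv), CH2Cl2, −78 to 0 °C
Reagents that add atoms: tert-butyldimethylsilyl triflate, CC(C)(C)[Si](C)(C)OS(=O)(=O)C(F)(F)F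
Why: Soft enolisation of the ethyl ketone with the silyl triflate and amine gives the cross-conjugated 2-silyloxy diene, with the thermodynamically preferred (Z) enol ether placing the C17 methyl group on the outside of the diene.

**Step 12**
Reactants: 16 silyloxy diene–allene
Product: 17 (5R,8S,10R,9(11)Z,13E)-7-[(tert-butyldimethylsilyl)oxy]-15-[(tert-butyldiphenylsilyl)oxy]labda-6,9(11),13-triene (5-H anti to 10-CH3, 8-CH3 syn to 10-CH3)
Conditions: toluene (0.005 M), 2,6-di-tert-butyl-4-methylphenol (0.1 equiv), 150–165 °C, base-washed sealed tube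
Reagents that add atoms: none
Why: Proposed new method: on heating, the (Z)-2-silyloxy diene C5=C6–C7=C8 and the proximal C9=C10 π bond of the unactivated 1,1,3-trisubstituted allene should combine in a concerted, suprafacial thermal [4+2] cycloaddition (type 1 intramolecular Diels–Alder reaction), driven by the strain of the sp carbon C9 and helped by the C4 gem-dimethyl group on the tether, and the closest known reaction types are the thermal and metal-promoted intramolecular [4+2] reactions of tethered diene–allenes and the axis-to-centre chirality transfer of enantioenriched allenes in cycloadditions. Ring B (C5–C10) is closed by the cycloaddition itself through the new C5–C10 and C8–C9 bonds, and ring A (C1–C5 with C10) is closed as the tether ring by the same C5–C10 bond, six-membered for the proximal allene bond against seven-membered for the distal C9=C11 bond, which secures the periselectivity. The quaternary centre C10 is controlled by the allene axis, because the C12 chain on C11 lies in the plane of the reacting p orbitals and leaves only the face that carries the C11 hydrogen open to the diene, so the (aR) axis gives (10R). C5 is controlled relative to C10 by the tether-exo, methyl-endo chair-like transition state, which gives the trans ring fusion, whereas C8 follows from the (Z) enol ether and is erased in step 13. The selectivity that the step needs most is this anti over syn mode, and since either mode must place one C10 substituent 1,3-diaxial to a C4 methyl group the preference rests only on the unstrained chair of the exo tether and is the main uncertainty of the route. The exocyclic C9=C11 alkene that results is the masked form of the C8=C9 enone.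

**Step 13**
Reactants: 17 cycloadduct
Product: 19 (4aR,8aR)-4-[(3E)-5-hydroxy-3-methylpent-3-en-1-yl]-3,4a,8,8-tetramethyl-4a,5,6,7,8,8a-hexahydronaphthalen-2(1H)-one, via deconjugated ketone 18 (not isolated)
Conditions: Bu4NF (3 equiv), THF, 0 to 25 °C; then DBU (0.5 equiv), 25 °C
Reagents that add atoms: none
Why: Fluoride cleaves the silyl enol ether and the silyl ether, and base-mediated prototropic shift through the dienolate moves the exocyclic C9=C11 double bond into conjugation as the tetrasubstituted C8=C9 enone, which erases the C8 centre and the alkylidene geometry.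

**Step 14**
Reactants: 19 hydroxy enone
Product: 20 (2S,4aR,8aR)-4-[(3E)-5-hydroxy-3-methylpent-3-en-1-yl]-3,4a,8,8-tetramethyl-1,2,4a,5,6,7,8,8a-octahydronaphthalen-2-ol
Conditions: (R)-2-methyl-CBS-oxazaborolidine [(3aR)-1-methyl-3,3-diphenyltetrahydro-1H,3H-pyrrolo[1,2-c][1,3,2]oxazaborole] (0.5 equiv), catecholborane (3 equiv), toluene, −78 to −40 °C; then MeOH, aqueous NaOH
Reagents that add atoms: none
Why: CBS reduction in which the (R)-oxazaborolidine delivers hydride to the enone carbonyl with the alkenyl carbon C8 as the large group, which sets (7S) under reagent control, while catecholborane at low temperature leaves the trisubstituted alkene alone.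

**Step 15**
Reactants: 20 diol
Product: 21 (2S,4aR,8aR)-4-[(3E)-5-acetoxy-3-methylpent-3-en-1-yl]-3,4a,8,8-tetramethyl-1,2,4a,5,6,7,8,8a-octahydronaphthalen-2-yl acetate (CNP0275583.1)
Conditions: Ac2O (4 equiv), pyridine, 4-(dimethylamino)pyridine (0.1 equiv), CH2Cl2, 0 to 25 °C
Reagents that add atoms: acetic anhydride, CC(=O)OC(C)=O
Why: Standard nucleophile-catalysed acylation converts the primary and the secondary allylic hydroxyl into acetates without touching the stereocentres.

**Compound list**
1 | but-2-yn-1-ol | CC#CCO | starting material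
2 | but-2-ynal | CC#CC=O | intermediate
3 | methyl 3-methylbut-2-enoate | COC(=O)C=C(C)C | starting material
4 | tert-butyl[(1-methoxy-3-methylbuta-1,3-dien-1-yl)oxy]dimethylsilane (ketene acetal geometry not defined) | COC(=CC(C)=C)O[Si](C)(C)C(C)(C)C | intermediate
5 | methyl (2E,5S)-5-hydroxy-3-methyloct-2-en-6-ynoate | CC#C[C@@H](O)C/C(C)=C/C(=O)OC | intermediate
6 | (2E,5S)-3-methyloct-2-en-6-yne-1,5-diol | CC#C[C@@H](O)C/C(C)=C/CO | intermediate
7 | (4S,6E)-8-[(tert-butyldiphenylsilyl)oxy]-6-methyloct-6-en-2-yn-4-ol | CC#C[C@@H](O)C/C(C)=C/CO[Si](c1ccccc1)(c1ccccc1)C(C)(C)C | intermediate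
8 | (4S,6E)-8-[(tert-butyldiphenylsilyl)oxy]-6-methyloct-6-en-2-yn-4-yl diethyl phosphate | CC#C[C@@H](OP(=O)(OCC)OCC)C/C(C)=C/CO[Si](c1ccccc1)(c1ccccc1)C(C)(C)C | intermediate
9 | 2,2-dimethylpent-4-enal | C=CCC(C)(C)C=O | starting material
10 | 5,5-dimethoxy-4,4-dimethylpent-1-ene | C=CCC(C)(C)C(OC)OC | intermediate
11 | 9-(5,5-dimethoxy-4,4-dimethylpentyl)-9-borabicyclo[3.3.1]nonane | COC(OC)C(C)(C)CCCB1C2CCCC1CCC2 | intermediate
12 | tert-butyl{[(2E)-12,12-dimethoxy-3,7,11,11-tetramethyldodeca-2,5,6-trien-1-yl]oxy}diphenylsilane, (aR) allene axis (M helicity) | [H]C(C/C(C)=C/CO[Si](c1ccccc1)(c1ccccc1)C(C)(C)C)=[C@@]=C(C)CCCC(C)(C)C(OC)OC | intermediate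
13 | (10E)-12-[(tert-butyldiphenylsilyl)oxy]-2,2,6,10-tetramethyldodeca-6,7,10-trienal, (aR) allene axis | [H]C(C/C(C)=C/CO[Si](c1ccccc1)(c1ccccc1)C(C)(C)C)=[C@@]=C(C)CCCC(C)(C)C=O | intermediate
14 | diethyl (2-oxobutyl)phosphonate | CCC(=O)CP(=O)(OCC)OCC | starting material
15 | (4E,14E)-16-[(tert-butyldiphenylsilyl)oxy]-6,6,10,14-tetramethylhexadeca-4,10,11,14-tetraen-3-one, (aR) allene axis | [H]C(C/C(C)=C/CO[Si](c1ccccc1)(c1ccccc1)C(C)(C)C)=[C@@]=C(C)CCCC(C)(C)/C=C/C(=O)CC | intermediate
16 | (2Z,4E,14E)-3-[(tert-butyldimethylsilyl)oxy]-16-[(tert-butyldiphenylsilyl)oxy]-6,6,10,14-tetramethylhexadeca-2,4,10,11,14-pentaene, (aR) allene axis | [H]C(C/C(C)=C/CO[Si](c1ccccc1)(c1ccccc1)C(C)(C)C)=[C@@]=C(C)CCCC(C)(C)/C=C/C(O[Si](C)(C)C(C)(C)C)=C/C | intermediate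
17 | (5R,8S,10R,9(11)Z,13E)-7-[(tert-butyldimethylsilyl)oxy]-15-[(tert-butyldiphenylsilyl)oxy]labda-6,9(11),13-triene (labdane numbering, trans-fused) | CC(C)(C)[Si](c1ccccc1)(c1ccccc1)OC/C=C(\C)C/C=C1/[C@H](C)C(O[Si](C)(C)C(C)(C)C)=C[C@@H]2C(C)(C)CCC[C@@]12C | intermediate
18 | (5R,8S,10R,9(11)Z,13E)-15-hydroxylabda-9(11),13-dien-7-one (labdane numbering) | OC/C=C(\C)C/C=C1/[C@H](C)C(=O)C[C@@H]2C(C)(C)CCC[C@@]12C | intermediate
19 | (4aR,8aR)-4-[(3E)-5-hydroxy-3-methylpent-3-en-1-yl]-3,4a,8,8-tetramethyl-4a,5,6,7,8,8a-hexahydronaphthalen-2(1H)-one | OC/C=C(\C)CCC1=C(C)C(=O)C[C@@H]2C(C)(C)CCC[C@@]12C | intermediate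
20 | (2S,4aR,8aR)-4-[(3E)-5-hydroxy-3-methylpent-3-en-1-yl]-3,4a,8,8-tetramethyl-1,2,4a,5,6,7,8,8a-octahydronaphthalen-2-ol | OC/C=C(\C)CCC1=C(C)[C@@H](O)C[C@@H]2C(C)(C)CCC[C@@]12C | intermediate
21 | (2S,4aR,8aR)-4-[(3E)-5-acetoxy-3-methylpent-3-en-1-yl]-3,4a,8,8-tetramethyl-1,2,4a,5,6,7,8,8a-octahydronaphthalen-2-yl acetate | CC(=O)OC/C=C(\C)CCC1=C(C)[C@@H](OC(C)=O)C[C@@H]2C(C)(C)CCC[C@@]12C | target

**Step count**
Total: 15 steps. Longest linear sequence: 13 steps (steps 1, 3, 4, 5, 6, 8, 9, 10, 11, 12, 13, 14, 15).

**Steps most likely to fail**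

Step 12. What may go wrong: the tether-endo (syn) transition state or addition to the distal allene bond may compete, and slow cyclisation may let the silyl dienol ether degrade at the temperature needed. Fallback with known chemistry: setting out from 16, the ring closure is run as the nickel-catalysed intramolecular [4+2] cycloaddition of tethered diene–allenes (Ni(cod)2 as the source of zerovalent nickel, tris(2-biphenylyl) phosphite, THF, 25–40 °C). This is a documented reaction of unactivated diene–allene pairs that engages the tethered allene bond and builds angular methyl centres. It replaces the pericyclic transition state by oxidative cyclisation to a nickelacycle and reductive elimination near room temperature, so the thermal side reactions fall away. The metal should bind the allene face anti to C12, which keeps the axis-to-C10 transfer. The route is rejoined at 17.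

Step 8. What may go wrong: incomplete 1,3-anti transfer, or α-substitution at the carbinol carbon because the γ-carbon already bears a methyl group, would erode the allene enantiopurity. Fallback: setting out from 7, the alcohol is converted with methyl chloroformate and pyridine into (4S,6E)-8-[(tert-butyldiphenylsilyl)oxy]-6-methyloct-6-en-2-yn-4-yl methyl carbonate F1. F1 is coupled with the same alkylborane 11 under Pd(PPh3)4 catalysis (THF, 60 °C, no added base). Anti oxidative addition gives an allenylpalladium methoxide, the methoxide activates the borane for transmetalation, and reductive elimination gives the allene with overall anti transfer. The route is rejoined at 12.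

Step 14. What may go wrong: the substrate's own preference for axial hydride delivery may override the reagent and give the C7 epimer, or the facial selectivity may be poor. Fallback: setting out from 19, Luche reduction (NaBH4, CeCl3·7H2O, MeOH, −40 °C) is used to give, by axial attack, (2R,4aR,8aR)-4-[(3E)-5-hydroxy-3-methylpent-3-en-1-yl]-3,4a,8,8-tetramethyl-1,2,4a,5,6,7,8,8a-octahydronaphthalen-2-ol F2. A Mitsunobu reaction with acetic acid (PPh3, diisopropyl azodicarboxylate, AcOH in excess, toluene, 0 to 25 °C) then inverts C7 and esterifies the primary C15 hydroxyl in the same operation. The route is rejoined at 21.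

**Further compounds**
F0 | step 12 | none | none
F1 | step 8 | (4S,6E)-8-[(tert-butyldiphenylsilyl)oxy]-6-methyloct-6-en-2-yn-4-yl methyl carbonate | CC#C[C@@H](OC(=O)OC)C/C(C)=C/CO[Si](c1ccccc1)(c1ccccc1)C(C)(C)C
F2 | step 14 | (2R,4aR,8aR)-4-[(3E)-5-hydroxy-3-methylpent-3-en-1-yl]-3,4a,8,8-tetramethyl-1,2,4a,5,6,7,8,8a-octahydronaphthalen-2-ol | OC/C=C(\C)CCC1=C(C)[C@H](O)C[C@@H]2C(C)(C)CCC[C@@]12C
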